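## Retrosynthetic overview

1. The enone Cα=Cβ bond is cut last (Claisen–Schmidt): calyxin H ⇒ a 3'-alkylated 2',4'-dihydroxy-6'-methoxyacetophenone plus a protected 4-hydroxybenzaldehyde.
2. Key disconnection: the C7–aryl (central ring) and C7–C6 bonds are cut together. One catalytic, enantioselective three-component coupling joins the acetyl-phloroglucinol methyl ether, 4-acetoxybenzaldehyde and an (E)-alkenylboronic acid that already carries C1–C6 and the C3 carbinol.
3. In that step the central ring is dearomatised to an ortho-quinone methide and re-aromatised by catalyst-controlled alkenyl transfer, which sets C7.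
4. The alkenylboronic acid comes from hydroboration of (S)-1-phenylhex-5-yn-3-ol, made by asymmetric propargylation of 3-phenylpropanal (sets C3).
5. No ring is built: all three benzene rings are bought.

Assumption: every compound marked "starting material" in the compound list is bought as a catalogue chemical.
Assumption: the sense of induction of each chiral catalyst is assigned by analogy with its established use ((R)-phosphoric acid: Re-face attack giving 3S; (R)-biphenol: 7S); if a first run shows the opposite sense, the antipodal catalyst is used and nothing else changes.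

The target is (3S,7S) in diarylheptanoid numbering, with both alkenes E.

## Route

Step 1
Reactants: 1 3-phenylpropanal; 2 allenylboronic acid pinacol ester (4,4,5,5-tetramethyl-2-(propa-1,2-dien-1-yl)-1,3,2-dioxaborolane)
Product: 4 (S)-1-phenylhex-5-yn-3-ol, via pinacol borate ester 3 (not isolated)
Conditions: (R)-TRIP [(R)-3,3'-bis(2,4,6-triisopropylphenyl)-1,1'-binaphthyl-2,2'-diyl hydrogen phosphate] (10 mol%), 4 Å MS, toluene, 0 °C, 48 h; aq. NaHCO3
Reagents that add atoms: none
Why: Chiral phosphoric acid-catalysed asymmetric propargylation (SE2' allenylboration through a closed six-membered transition state) in which the phosphate binds the boronate oxygen and the formyl C–H, so the γ-carbon of the allenyl unit adds to the Re face of the aldehyde and sets the 3S carbinol; SE2' transfer gives only the homopropargylic alcohol, and the minor enantiomer (about 5%) is removed later as a diastereomer.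

Step 2
Reactants: 4 (S)-1-phenylhex-5-yn-3-ol
Product: 7 [(1E,4S)-4-hydroxy-6-phenylhex-1-en-1-yl]boronic acid, via O-boryl alkyne 5 (not isolated), via bis-boryl alkene 6 (not isolated)
Conditions: catecholborane (2.5 equiv), THF, 0 °C (H2 evolution) then 70 °C, 4 h; H2O, rt, 2 h
Reagents that add atoms: catecholborane, B1Oc2ccccc2O1; water, O
Why: Brown hydroboration of a terminal alkyne: the first equivalent of catecholborane caps the hydroxyl, the second adds syn and anti-Markovnikov to give the (E)-alkenyl catechol boronate, and water hydrolyses both B–O catechol units to the free boronic acid without touching the carbinol centre.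

Step 3
Reactants: 7 [(1E,4S)-4-hydroxy-6-phenylhex-1-en-1-yl]boronic acid; 8 1-(2,4-dihydroxy-6-methoxyphenyl)ethan-1-one; 9 4-formylphenyl acetate
Product: 13 1-{2,4-dihydroxy-3-[(1S,2E,5S)-5-hydroxy-1-(4-hydroxyphenyl)-7-phenylhept-2-en-1-yl]-6-methoxyphenyl}ethan-1-one, via carbinol 10 (not isolated), via quinone methide 11 (not isolated), via aryl acetate 12 (not isolated)
Conditions: (R)-3,3'-dibromo-1,1'-bi-2-naphthol (20 mol%), 4 Å MS, PhCF3, 60 °C, 48 h (8 : 9 : 7 = 1 : 1.3 : 1.6); then MeOH, K2CO3 (cat.), rt, 3 h
Reagents that add atoms: none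
Why: Proposed new method: a catalytic asymmetric three-component Petasis-type condensation in which boron-templated ortho-hydroxyalkylation (Friedel–Crafts type) of phenol 8 by aldehyde 9 gives carbinol 10 held as a cyclic boronate, loss of water dearomatises the ring to ortho-quinone methide 11, and the chiral biphenol, exchanged onto the boron of 7 (whose own secondary carbinol self-esterifies boron under sieves, giving the exchange-labile sec-alkyl boronate the catalyst needs), forms a boron "ate" complex on the quinone methide oxygen that transfers the alkenyl group with retention of E geometry through a closed six-membered transition state to one face of the exocyclic carbon, re-aromatising the ring and setting C7 as S under catalyst control; the closest known reaction type is the chiral-biphenol-catalysed condensation of electron-rich phenols, aldehydes and alkenyl boronates and the related addition of alkenyl boronates to preformed ortho-quinone methides; C3 of 8 should react because it is the only ring carbon ortho to both hydroxyls while C5 is screened by the in-plane O-methyl group, the acetoxy group blocks a para-quinone methide pathway and makes 9 more electrophilic, and the closing K2CO3/MeOH transesterification removes the aryl acetate so that no ester enters step 4.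

Step 4
Reactants: 13 1-{2,4-dihydroxy-3-[(1S,2E,5S)-5-hydroxy-1-(4-hydroxyphenyl)-7-phenylhept-2-en-1-yl]-6-methoxyphenyl}ethan-1-one; 14 4-(tetrahydro-2H-pyran-2-yloxy)benzaldehyde (racemic)
Product: 16 calyxin H, via tetrahydropyranyl chalcone 15 (not isolated)
Conditions: LiN(SiMe3)2 (5.5 equiv), THF, −78 → 0 °C; 14 (2 equiv), 0 °C → rt, 16 h; then 1 M HCl, THF–H2O, rt, 1 h
Reagents that add atoms: none
Why: Claisen–Schmidt (crossed aldol) condensation run on the lithium polyanion of the unprotected polyphenol, where E1cB dehydration gives the (E)-enone and the aprotic medium keeps the 2'-oxygen as a lithium chelate so the chalcone cannot close to the flavanone; C7–H is not removed because its ring carries two ortho phenoxides, dilute acid then hydrolyses the aryl tetrahydropyranyl acetal, and no stereocentre is formed or touched (the 7-epimer and 3-epimer traces are removed by reverse-phase HPLC).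

## Compound list

1 | 3-phenylpropanal | O=CCCc1ccccc1 | starting material
2 | allenylboronic acid pinacol ester | C=C=CB1OC(C)(C)C(C)(C)O1 | starting material
3 | (S)-4,4,5,5-tetramethyl-2-[(1-phenylhex-5-yn-3-yl)oxy]-1,3,2-dioxaborolane (not isolated) | C#CC[C@@H](OB1OC(C)(C)C(C)(C)O1)CCc1ccccc1 | intermediate
4 | (S)-1-phenylhex-5-yn-3-ol | C#CC[C@@H](O)CCc1ccccc1 | intermediate
5 | (S)-2-[(1-phenylhex-5-yn-3-yl)oxy]-1,3,2-benzodioxaborole (not isolated) | C#CC[C@@H](OB1Oc2ccccc2O1)CCc1ccccc1 | intermediate
6 | 2-[(1E,4S)-4-(1,3,2-benzodioxaborol-2-yloxy)-6-phenylhex-1-en-1-yl]-1,3,2-benzodioxaborole (not isolated) | O1c2ccccc2OB1/C=C/C[C@@H](OB1Oc2ccccc2O1)CCc1ccccc1 | intermediate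
7 | [(1E,4S)-4-hydroxy-6-phenylhex-1-en-1-yl]boronic acid | OB(O)/C=C/C[C@@H](O)CCc1ccccc1 | intermediate
8 | 1-(2,4-dihydroxy-6-methoxyphenyl)ethan-1-one | COc1cc(O)cc(O)c1C(C)=O | starting material
9 | 4-formylphenyl acetate (4-acetoxybenzaldehyde) | CC(=O)Oc1ccc(C=O)cc1 | starting material
10 | 4-[(3-acetyl-2,6-dihydroxy-4-methoxyphenyl)(hydroxy)methyl]phenyl acetate (either configuration, held as cyclic boronate; not isolated) | COc1cc(O)c(C(O)c2ccc(OC(C)=O)cc2)c(O)c1C(C)=O | intermediate
11 | 4-[(3-acetyl-2-hydroxy-4-methoxy-6-oxocyclohexa-2,4-dien-1-ylidene)methyl]phenyl acetate (ortho-quinone methide; not isolated) | COC1=CC(=O)C(=Cc2ccc(OC(C)=O)cc2)C(O)=C1C(C)=O | intermediate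
12 | 4-[(1S,2E,5S)-1-(3-acetyl-2,6-dihydroxy-4-methoxyphenyl)-5-hydroxy-7-phenylhept-2-en-1-yl]phenyl acetate (not isolated) | COc1cc(O)c([C@@H](/C=C/C[C@@H](O)CCc2ccccc2)c2ccc(OC(C)=O)cc2)c(O)c1C(C)=O | intermediate
13 | 1-{2,4-dihydroxy-3-[(1S,2E,5S)-5-hydroxy-1-(4-hydroxyphenyl)-7-phenylhept-2-en-1-yl]-6-methoxyphenyl}ethan-1-one | COc1cc(O)c([C@@H](/C=C/C[C@@H](O)CCc2ccccc2)c2ccc(O)cc2)c(O)c1C(C)=O | intermediate
14 | 4-(tetrahydro-2H-pyran-2-yloxy)benzaldehyde (racemic) | O=Cc1ccc(OC2CCCCO2)cc1 | starting material
15 | (E)-1-{2,4-dihydroxy-3-[(1S,2E,5S)-5-hydroxy-1-(4-hydroxyphenyl)-7-phenylhept-2-en-1-yl]-6-methoxyphenyl}-3-[4-(tetrahydro-2H-pyran-2-yloxy)phenyl]prop-2-en-1-one (mixture at the acetal carbon; not isolated) | COc1cc(O)c([C@@H](/C=C/C[C@@H](O)CCc2ccccc2)c2ccc(O)cc2)c(O)c1C(=O)/C=C/c1ccc(OC2CCCCO2)cc1 | intermediate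
16 | calyxin H, (E)-1-{2,4-dihydroxy-3-[(1S,2E,5S)-5-hydroxy-1-(4-hydroxyphenyl)-7-phenylhept-2-en-1-yl]-6-methoxyphenyl}-3-(4-hydroxyphenyl)prop-2-en-1-one | COc1cc(O)c([C@@H](/C=C/C[C@@H](O)CCc2ccccc2)c2ccc(O)cc2)c(O)c1C(=O)/C=C/c1ccc(O)cc1 | target

## Step count

Total steps: 4. Longest linear sequence: 4 (1 → 4 → 7 → 13 → 16).

## Steps most likely to fail and fallbacks

**Step 3 (key three-component coupling).** The risks are an unruly polyfunctional boronic acid, C5 instead of C3 attack on 8, triarylmethane formation and modest selectivity at C7. The fallback sets out from 8 (with 9) and comes back at 13; it no longer carries the side chain on boron. Compounds 8, 9 and commercial dibutyl vinylboronate are combined under the same biphenol catalysis, where a simple dialkyl vinylboronate tolerates forcing and catalyst screening. This gives, by way of 10 and 11, the vinyl adduct 4-[(1S)-1-(3-acetyl-2,6-dihydroxy-4-methoxyphenyl)prop-2-en-1-yl]phenyl acetate F1. F1 is methanolysed in the flask to 1-{2,4-dihydroxy-3-[(1S)-1-(4-hydroxyphenyl)prop-2-en-1-yl]-6-methoxyphenyl}ethan-1-one F2, a small compound on which regioisomer and enantiomer purity can be secured by crystallisation or chiral HPLC. Separately, 1 is allylated (allylboronic acid pinacol ester, (R)-TRIP phosphoric acid) to (3S)-1-phenylhex-5-en-3-ol F3. Olefin cross-metathesis of F2 with excess F3 (second-generation Hoveyda–Grubbs catalyst, CH2Cl2, 40 °C; E-selective because of the bulky diarylmethyl group) gives 13.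

**Step 4 (late aldol on a penta-anion).** The risks are poor solubility or reactivity of the polyanion and flavanone closure. The fallback sets out from 8 and comes back at 16; the last two steps are inverted so the enolate chemistry is done on the small acetophenone. Compounds 8 and 14 are condensed with LiN(SiMe3)2 as in step 4 to give (E)-1-(2,4-dihydroxy-6-methoxyphenyl)-3-[4-(tetrahydro-2H-pyran-2-yloxy)phenyl]prop-2-en-1-one F4. F4 is hydrolysed in the acidic quench to helichrysetin, (E)-1-(2,4-dihydroxy-6-methoxyphenyl)-3-(4-hydroxyphenyl)prop-2-en-1-one F5, which is crystalline and can be purified in bulk. F5 then replaces 8 in the three-component coupling of step 3 with 9 and 7; the side reaction to watch is conjugate alkenylation of the enone, which should be slow for this electron-rich, hydrogen-bonded acceptor. The coupling gives calyxin H 4''-O-acetate, 4-[(1S,2E,5S)-1-{2,6-dihydroxy-3-[(E)-3-(4-hydroxyphenyl)prop-2-enoyl]-4-methoxyphenyl}-5-hydroxy-7-phenylhept-2-en-1-yl]phenyl acetate F6. Neutral deacetylation (NH4OAc, aqueous MeOH, rt), which does not trigger flavanone closure, gives 16.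

**Step 2 (hydroboration with a free hydroxyl, isolation of a polar boronic acid).** The fallback sets out from 4 and comes back at 7; hydrometalation and halogen–metal exchange replace hydroboration. Schwartz hydrozirconation with Cp2Zr(H)Cl (2.2 equiv, THF, rt; the first equivalent is spent on the hydroxyl) followed by I2 gives (3S,5E)-6-iodo-1-phenylhex-5-en-3-ol F7. MeLi (1 equiv, to form the alkoxide), then t-BuLi (2 equiv, Et2O, −78 °C), B(OiPr)3 and hydrolytic work-up give 7.

## Further compounds

F1 | step 3 | 4-[(1S)-1-(3-acetyl-2,6-dihydroxy-4-methoxyphenyl)prop-2-en-1-yl]phenyl acetate | COc1cc(O)c([C@@H](C=C)c2ccc(OC(C)=O)cc2)c(O)c1C(C)=O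
F2 | step 3 | 1-{2,4-dihydroxy-3-[(1S)-1-(4-hydroxyphenyl)prop-2-en-1-yl]-6-methoxyphenyl}ethan-1-one | COc1cc(O)c([C@@H](C=C)c2ccc(O)cc2)c(O)c1C(C)=O
F3 | step 3 | (3S)-1-phenylhex-5-en-3-ol | C=CC[C@@H](O)CCc1ccccc1
F4 | step 4 | (E)-1-(2,4-dihydroxy-6-methoxyphenyl)-3-[4-(tetrahydro-2H-pyran-2-yloxy)phenyl]prop-2-en-1-one | COc1cc(O)cc(O)c1C(=O)/C=C/c1ccc(OC2CCCCO2)cc1
F5 | step 4 | helichrysetin, (E)-1-(2,4-dihydroxy-6-methoxyphenyl)-3-(4-hydroxyphenyl)prop-2-en-1-one | COc1cc(O)cc(O)c1C(=O)/C=C/c1ccc(O)cc1
F6 | step 4 | calyxin H 4''-O-acetate, 4-[(1S,2E,5S)-1-{2,6-dihydroxy-3-[(E)-3-(4-hydroxyphenyl)prop-2-enoyl]-4-methoxyphenyl}-5-hydroxy-7-phenylhept-2-en-1-yl]phenyl acetate | COc1cc(O)c([C@@H](/C=C/C[C@@H](O)CCc2ccccc2)c2ccc(OC(C)=O)cc2)c(O)c1C(=O)/C=C/c1ccc(O)cc1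
F7 | step 2 | (3S,5E)-6-iodo-1-phenylhex-5-en-3-ol | I/C=C/C[C@@H](O)CCc1ccccc1
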